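**Retrosynthetic overview**
1. Target 19 ⇐ acetonide removal ⇐ butenolide ring closed last by ring-closing metathesis of an allyl 2-substituted acrylate.
2. C11–C12 bond and the C11 carbinol ⇐ Felkin–Anh-controlled zinc Barbier addition of allyl 2-(bromomethyl)acrylate to a C11 aldehyde.
3. Aldehyde ⇐ 3,11,19-triol ⇐ one LiAlH4 reduction of a bicyclic β-keto ester (sets 3-OH, frees C19-OH and C11-OH, releases the auxiliary).
4. Rings A and B together ⇐ auxiliary-controlled Mn(OAc)3/Cu(OAc)2 oxidative radical bicyclization of an acyclic dienyl α-methyl-β-keto ester (C4–C5, then C10–C9; sets C4, C5, C10, C9 and the exocyclic alkene).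
5. Acyclic precursor ⇐ acetoacetate dianion + 8-bromogeranyl acetate (from geranyl acetate). Ring order: A then B in one operation, butenolide last.

Assumption: the (1R,2S,5R)-8-phenylmenthyl ester is taken to give the 10β-methyl (podocarpic) series in this cyclization, so the (1S,2R,5S)-auxiliary is used for the 10α-methyl series of the target; if the sense is the reverse, the antipodal auxiliary is used with no other change.

Convention: labdane numbering for the decalin (C17 exocyclic methylene carbon, C18 methyl and C19 oxygenated carbon on C4, C20 methyl on C10, C11 on C9); α is below and β above the usual drawing. The target is 3α-OH (equatorial), 4α-CH2OH (axial), 5β-H, 9β-H, 10α-CH3, 11R.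

**Route**

Step 1
Reactants: 1 geranyl acetate
Product: 2 (2E,6E)-8-hydroxy-3,7-dimethylocta-2,6-dien-1-yl acetate
Conditions: SeO2 (0.2 equiv), t-BuOOH (3 equiv), salicylic acid (0.1 equiv), CH2Cl2, rt, 36 h
Reagents that add atoms: selenium dioxide, O=[Se]=O (delivers the oxygen, catalytic); tert-butyl hydroperoxide, CC(C)(C)OO (terminal oxygen source)
Why: Sharpless SeO2/t-BuOOH allylic oxidation (ene then [2,3]-shift) attacks the electron-rich terminal alkene remote from the acetate and is selective for the (E)-methyl group, giving the E-CH2OH geometry that later becomes the trans ring fusion.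

Step 2
Reactants: 2 (2E,6E)-8-hydroxy-3,7-dimethylocta-2,6-dien-1-yl acetate
Product: 3 (2E,6E)-8-bromo-3,7-dimethylocta-2,6-dien-1-yl acetate
Conditions: PBr3 (0.4 equiv), Et2O, −10 → 0 °C; used crude
Reagents that add atoms: phosphorus tribromide, BrP(Br)Br
Why: PBr3 bromination of a primary allylic alcohol proceeds by SN2 without allylic shift at low temperature, keeping both E alkenes and the acetate intact.

Step 3
Reactants: 4 ethyl 2-methyl-3-oxobutanoate; 5 (+)-8-phenylmenthol, (1S,2R,5S)-5-methyl-2-(2-phenylpropan-2-yl)cyclohexan-1-ol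
Product: 6 (1S,2R,5S)-8-phenylmenthyl 2-methyl-3-oxobutanoate (epimers at the acyl α-carbon)
Conditions: DMAP (0.3 equiv), toluene, reflux, 4 Å sieves to remove EtOH
Reagents that add atoms: none
Why: DMAP-catalysed β-keto ester transesterification (Taber, via the acylketene) needs one α-hydrogen, which 4 has, and loads the recoverable auxiliary; the epimeric α-centre is erased in step 5.

Step 4
Reactants: 6 (1S,2R,5S)-8-phenylmenthyl 2-methyl-3-oxobutanoate; 3 (2E,6E)-8-bromo-3,7-dimethylocta-2,6-dien-1-yl acetate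
Product: 8 (1S,2R,5S)-8-phenylmenthyl (6E,10E)-12-acetoxy-2,6,10-trimethyl-3-oxododeca-6,10-dienoate, via sodium lithium dienolate 7 (not isolated)
Conditions: NaH (1.1 equiv), THF, 0 °C; n-BuLi (1.05 equiv), 0 °C; then 3, −78 → 0 °C; 1 M HCl quench
Reagents that add atoms: none
Why: Weiler acetoacetate dianion alkylation: the terminal (γ) carbanion of 7 displaces the primary allylic bromide by SN2 much faster than it attacks the acetate at low temperature, forming the C1–C2 bond with both E alkenes untouched.

Step 5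
Reactants: 8 (1S,2R,5S)-8-phenylmenthyl (6E,10E)-12-acetoxy-2,6,10-trimethyl-3-oxododeca-6,10-dienoate
Product: 9 (1S,2R,5S)-8-phenylmenthyl 11-acetoxy-3-oxo-12,13,14,15,16-pentanorlabd-8(17)-en-19-oate (trans-decalin; 4α-CO2R axial, 4β-CH3, 5β-H, 9β-H with equatorial CH2OAc, 10α-CH3, exocyclic C8=CH2)
Conditions: Mn(OAc)3·2H2O (2.2 equiv), Cu(OAc)2·H2O (1.0 equiv), degassed AcOH, 25 °C, 0.05 M; chromatography to remove the minor auxiliary diastereomer
Reagents that add atoms: none
Why: Snider-type oxidative free-radical polyene cyclization, in which Mn(OAc)3 (trivalent manganese) oxidises the β-keto ester to the planar C4 radical, which closes 6-endo onto C5 through a chair with the ester axial on the face not covered by the auxiliary's phenyl ring; the C10 tertiary radical then closes 6-endo onto the (E)-C8=C9 alkene through a second chair (trans fusion, equatorial C11), and Cu(OAc)2 (divalent copper) oxidises the C8 radical with β-hydride loss to the less substituted exocyclic alkene, so C4, C5, C10 and C9 are set in this one step.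

Step 6
Reactants: 9 bicyclic keto ester
Product: 10 12,13,14,15,16-pentanorlabd-8(17)-ene-3α,11,19-triol (5β-H, 9β-H, 10α-CH3; 3-OH equatorial, C19H2OH axial)
Conditions: LiAlH4 (6 equiv), THF, 0 °C → reflux; then H2O work-up; auxiliary 5 recovered
Reagents that add atoms: none
Why: LiAlH4 global reduction: axial hydride attack on the C3 ketone from the β-face, away from the axial C19 group, gives the equatorial 3α-alcohol, the neopentyl ester is reduced to the C19 carbinol with release of 5, and the acetate is cleaved to the C11 alcohol.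

Step 7
Reactants: 10 3α,11,19-triol
Product: 11 3,19-O-isopropylidene-12,13,14,15,16-pentanorlabd-8(17)-ene-3α,11,19-triol (free C11-OH)
Conditions: Me2C(OMe)2 (3 equiv), PPTS (0.1 equiv), CH2Cl2, rt; aqueous work-up
Reagents that add atoms: 2,2-dimethoxypropane, COC(C)(C)OC
Why: Acid-catalysed transketalisation is selective for the only 1,3-diol (equatorial 3-OH and axial C19-OH close a chair 1,3-dioxane, as in andrographolide 3,19-acetonides), and any mixed ketal on the isolated C11-OH hydrolyses on work-up.

Step 8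
Reactants: 11 acetonide alcohol
Product: 12 3α,19-isopropylidenedioxy-12,13,14,15,16-pentanorlabd-8(17)-en-11-al (9β-H)
Conditions: Dess–Martin periodinane (1.3 equiv), pyridine (3 equiv), CH2Cl2, 0 °C; used at once
Reagents that add atoms: none
Why: Dess–Martin oxidation under buffered, non-enolising conditions gives the β,γ-unsaturated aldehyde without epimerising C9 or moving the exocyclic alkene into conjugation.

Step 9
Reactants: 13 2-(bromomethyl)acrylic acid; 14 allyl alcohol (3 equiv)
Product: 15 allyl 2-(bromomethyl)acrylate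
Conditions: H2SO4 (cat.), benzene, reflux, Dean–Stark
Reagents that add atoms: none
Why: Fischer esterification with azeotropic removal of the water formed is the standard entry to 2-(bromomethyl)acrylate esters and, being acid-mediated, does not displace the allylic bromide.

Step 10
Reactants: 12 C11 aldehyde; 15 allyl 2-(bromomethyl)acrylate (1.5 equiv)
Product: 17 allyl (11R)-11-hydroxy-3α,19-isopropylidenedioxy-15-norlabda-8(17),13-dien-16-oate, via 2-(allyloxycarbonyl)allylzinc bromide 16 (not isolated)
Conditions: Zn dust (3 equiv), THF/sat. aq NH4Cl (5:1), 0 °C → rt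
Reagents that add atoms: none
Why: Zinc Barbier (Luche aqueous) 2-(alkoxycarbonyl)allylation: allylzinc 16 gives the same connectivity from either allyl terminus, adds only to the aldehyde under near-neutral conditions that do not epimerise C9, and Felkin–Anh attack anti to the quaternary C10 branch, past C9–H, gives the (11R)-carbinol.

Step 11
Reactants: 17 (11R)-hydroxy allyl ester
Product: 18 3,19-O-isopropylidene-14-deoxy-11-hydroxyandrographolide (11R)
Conditions: second-generation Grubbs catalyst RuCl2(=CHPh)(H2IMes)(PCy3) (10 mol %), CH2Cl2 (0.005 M), 40 °C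
Reagents that add atoms: none
Why: Ring-closing metathesis: the ruthenium carbene loads on the monosubstituted allyl alkene and closes onto the 1,1-disubstituted acrylate alkene to give the α-substituted butenolide with loss of ethene, while the hindered exocyclic C8 methylene, which could only close to a tetrasubstituted alkene, stays out.

Step 12
Reactants: 18 acetonide butenolide
Product: 19 14-deoxy-11-hydroxyandrographolide
Conditions: AcOH/H2O (7:3), rt
Reagents that add atoms: none
Why: Mild acetal hydrolysis in aqueous acetic acid frees the 3,19-diol without affecting the butenolide, the homoallylic C11 alcohol, the exocyclic alkene or any stereocentre.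

**Compound list**
1 | geranyl acetate | CC(=O)OC/C=C(\C)CCC=C(C)C | starting material
2 | (2E,6E)-8-hydroxy-3,7-dimethylocta-2,6-dien-1-yl acetate | CC(=O)OC/C=C(\C)CC/C=C(\C)CO | intermediate
3 | (2E,6E)-8-bromo-3,7-dimethylocta-2,6-dien-1-yl acetate | CC(=O)OC/C=C(\C)CC/C=C(\C)CBr | intermediate
4 | ethyl 2-methyl-3-oxobutanoate | CCOC(=O)C(C)C(C)=O | starting material
5 | (+)-8-phenylmenthol, (1S,2R,5S) | O[C@H]1C[C@@H](C)CC[C@@H]1C(C)(C)c1ccccc1 | starting material
6 | (1S,2R,5S)-8-phenylmenthyl 2-methyl-3-oxobutanoate | CC(=O)C(C)C(=O)O[C@H]1C[C@@H](C)CC[C@@H]1C(C)(C)c1ccccc1 | intermediate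
7 | sodium lithium dienolate (dianion) of 6 | [Na+].[Li+].C=C([O-])C(C)=C([O-])O[C@H]1C[C@@H](C)CC[C@@H]1C(C)(C)c1ccccc1 | intermediate
8 | (1S,2R,5S)-8-phenylmenthyl (6E,10E)-12-acetoxy-2,6,10-trimethyl-3-oxododeca-6,10-dienoate | CC(=O)OC/C=C(\C)CC/C=C(\C)CCC(=O)C(C)C(=O)O[C@H]1C[C@@H](C)CC[C@@H]1C(C)(C)c1ccccc1 | intermediate
9 | (1S,2R,5S)-8-phenylmenthyl 11-acetoxy-3-oxo-12,13,14,15,16-pentanorlabd-8(17)-en-19-oate (4α-ester, 5β-H, 9β-H, 10α-CH3) | C=C1CC[C@@H]2[C@](C)(C(=O)O[C@H]3C[C@@H](C)CC[C@@H]3C(C)(C)c4ccccc4)C(=O)CC[C@@]2(C)[C@@H]1COC(C)=O | intermediate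
10 | 12,13,14,15,16-pentanorlabd-8(17)-ene-3α,11,19-triol (5β-H, 9β-H, 10α-CH3) | C=C1CC[C@@H]2[C@](C)(CO)[C@H](O)CC[C@@]2(C)[C@@H]1CO | intermediate
11 | 3,19-O-isopropylidene derivative of 10 (free C11-OH) | C=C1CC[C@@H]2[C@](C)(COC(C)(C)O3)[C@H]3CC[C@@]2(C)[C@@H]1CO | intermediate
12 | 3α,19-isopropylidenedioxy-12,13,14,15,16-pentanorlabd-8(17)-en-11-al | C=C1CC[C@@H]2[C@](C)(COC(C)(C)O3)[C@H]3CC[C@@]2(C)[C@@H]1C=O | intermediate
13 | 2-(bromomethyl)acrylic acid | OC(=O)C(=C)CBr | starting material
14 | allyl alcohol | C=CCO | starting material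
15 | allyl 2-(bromomethyl)acrylate | C=CCOC(=O)C(=C)CBr | intermediate
16 | 2-(allyloxycarbonyl)allylzinc bromide | C=CCOC(=O)C(=C)C[Zn]Br | intermediate
17 | allyl (11R)-11-hydroxy-3α,19-isopropylidenedioxy-15-norlabda-8(17),13-dien-16-oate | C=C1CC[C@@H]2[C@](C)(COC(C)(C)O3)[C@H]3CC[C@@]2(C)[C@@H]1[C@H](O)CC(=C)C(=O)OCC=C | intermediate
18 | 3,19-O-isopropylidene-14-deoxy-11-hydroxyandrographolide | C=C1CC[C@@H]2[C@](C)(COC(C)(C)O3)[C@H]3CC[C@@]2(C)[C@@H]1[C@H](O)CC1=CCOC1=O | intermediate
19 | 14-deoxy-11-hydroxyandrographolide | C=C1CC[C@@H]2[C@](C)(CO)[C@H](O)CC[C@@]2(C)[C@@H]1[C@H](O)CC1=CCOC1=O | target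

**Step count**
Total: 12 steps. Longest linear sequence: 10 steps (1, 2, 4, 5, 6, 7, 8, 10, 11, 12) from geranyl acetate.

**Steps most likely to fail, with fallbacks**

Step 5 (radical bicyclization). Risks are incomplete auxiliary control, Cu(OAc)2 trapping the C10 radical before the second ring closes, and endocyclic alkene isomers. The fallback sets out from 3 and 4 and comes back at 11. The dianion of 4 (NaH, then n-BuLi, THF, 0 °C) is alkylated with 3 to give ethyl (6E,10E)-12-acetoxy-2,6,10-trimethyl-3-oxododeca-6,10-dienoate F1, the small-ester substrate for which this cascade is best behaved. The same Mn(OAc)3/Cu(OAc)2 conditions give the racemic bicyclic ethyl keto ester F2 with the same relative configuration. LiAlH4 gives the racemic triol F3, and 2,2-dimethoxypropane/PPTS gives the racemic acetonide alcohol F4. Absolute configuration then comes from a lipase kinetic resolution (Pseudomonas cepacia lipase, vinyl acetate, i-Pr2O) at the primary C11 hydroxyl, as is known for albicanol-type alcohols. The enzyme is taken to acetylate the unwanted enantiomer to the acetate of ent-11 F5, leaving 11 to be collected.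

Step 10 (C11 configuration). The risk is that substrate control at the hindered aldehyde is low or favours the 11S epimer. The fallback sets out from 12 and comes back at 17. The Barbier product is taken on as the (11S)-epimer of 17 F6 (or the epimer mixture) and oxidised (Dess–Martin periodinane, pyridine, CH2Cl2, 0 °C) to the C11 ketone F7. This is reduced under reagent control with (S)-2-methyl-CBS-oxazaborolidine and catecholborane in toluene at −78 °C to 17, so the carbinol is set by hydride delivery to a ketone instead of carbon addition to the aldehyde.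

Step 11 (ring-closing metathesis). The risk is slow closure of the five-membered lactone from the ester's preferred s-trans conformer, or catalyst death on the acrylate. The fallback sets out from 12 and comes back at 18, building the butenolide by carbonylation. Zn/propargyl bromide in THF/aq NH4Cl gives the (11R)-homopropargylic alcohol F8. Its dianion (n-BuLi, 2.2 equiv, THF, −78 °C) is hydroxymethylated with paraformaldehyde to the ynediol F9. NaAlH2(OCH2CH2OMe)2 in THF, then I2 at −78 °C, gives the (13Z)-13-iodo-alkene diol F10 by hydroxyl-directed trans-hydroalumination. PdCl2(PPh3)2-catalysed carbonylative lactonisation (CO 1 atm, K2CO3, THF, 50 °C) closes the ring to 18.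

**Further compounds**
F1 | step 5 | ethyl (6E,10E)-12-acetoxy-2,6,10-trimethyl-3-oxododeca-6,10-dienoate | CC(=O)OC/C=C(\C)CC/C=C(\C)CCC(=O)C(C)C(=O)OCC
F2 | step 5 | racemic ethyl 11-acetoxy-3-oxo-12,13,14,15,16-pentanorlabd-8(17)-en-19-oate (both enantiomers) | C=C1CC[C@@H]2[C@](C)(C(=O)OCC)C(=O)CC[C@@]2(C)[C@@H]1COC(C)=O.C=C1CC[C@H]2[C@@](C)(C(=O)OCC)C(=O)CC[C@]2(C)[C@H]1COC(C)=O
F3 | step 5 | racemic triol (10 and its mirror image) | C=C1CC[C@@H]2[C@](C)(CO)[C@H](O)CC[C@@]2(C)[C@@H]1CO.C=C1CC[C@H]2[C@@](C)(CO)[C@@H](O)CC[C@]2(C)[C@H]1CO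
F4 | step 5 | racemic acetonide alcohol (11 and its mirror image) | C=C1CC[C@@H]2[C@](C)(COC(C)(C)O3)[C@H]3CC[C@@]2(C)[C@@H]1CO.C=C1CC[C@H]2[C@@](C)(COC(C)(C)O3)[C@@H]3CC[C@]2(C)[C@H]1CO
F5 | step 5 | C11 acetate of ent-11 | C=C1CC[C@H]2[C@@](C)(COC(C)(C)O3)[C@@H]3CC[C@]2(C)[C@H]1COC(C)=O
F6 | step 10 | (11S)-epimer of 17 | C=C1CC[C@@H]2[C@](C)(COC(C)(C)O3)[C@H]3CC[C@@]2(C)[C@@H]1[C@@H](O)CC(=C)C(=O)OCC=C
F7 | step 10 | allyl 3α,19-isopropylidenedioxy-11-oxo-15-norlabda-8(17),13-dien-16-oate | C=C1CC[C@@H]2[C@](C)(COC(C)(C)O3)[C@H]3CC[C@@]2(C)[C@@H]1C(=O)CC(=C)C(=O)OCC=C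
F8 | step 11 | (11R)-3α,19-isopropylidenedioxy-15,16-dinorlabd-8(17)-en-13-yn-11-ol | C=C1CC[C@@H]2[C@](C)(COC(C)(C)O3)[C@H]3CC[C@@]2(C)[C@@H]1[C@H](O)CC#C
F9 | step 11 | (11R)-3α,19-isopropylidenedioxy-16-norlabd-8(17)-en-13-yne-11,15-diol | C=C1CC[C@@H]2[C@](C)(COC(C)(C)O3)[C@H]3CC[C@@]2(C)[C@@H]1[C@H](O)CC#CCO
F10 | step 11 | (11R,13Z)-13-iodo-3α,19-isopropylidenedioxy-16-norlabda-8(17),13-diene-11,15-diol | C=C1CC[C@@H]2[C@](C)(COC(C)(C)O3)[C@H]3CC[C@@]2(C)[C@@H]1[C@H](O)C/C(I)=C/CO
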